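## The problem

Compound 23 is a linear chain of six benzene rings, A to F, joined only by five diaryl ether oxygens; it carries sixteen free phenolic hydroxyls and no stereocenter, so the whole task is regiochemical. Every ether oxygen sits between oxygenated positions: rings A, B and D are each bound to the next ring through a carbon flanked by two C–OH groups, and the pentaoxygenated rings C and E carry their two ether oxygens on neighbouring carbons, C1 next to the only C–H and C6 next to a C–OH. Such electron-rich, doubly ortho-substituted aryl–oxygen bonds are the least favourable case for Ullmann or SNAr chemistry, and in rings C and E the two neighbouring positions must also be told apart. The free polyphenol, with its pyrogallol-type rings, is oxidized readily by air in the presence of base, so all hydroxyls stay masked until the last step and are then freed under non-oxidizing conditions that leave the diaryl ethers intact. The molecule repeats itself, since rings B and D share one substitution pattern and rings C and E another, so one building block can serve twice in each case. Ring A is a 2-aryloxyphloroglucinol: in polyketide numbering its carbons C1, C3 and C5 carry oxygen in the alternating pattern of a 3,5-dioxohexanoate, and the ether oxygen to ring B sits on C6. Ring A can therefore be closed by a Claisen condensation of C6 onto C1 of a triketide equivalent that already bears the ring B oxygen, which turns the most hindered aryl–oxygen bond of the chain into an SN2 reaction at a primary carbon.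

## Retrosynthesis

**23 to 22.** The sixteen O–H groups are traced back to methyl ethers in 22. Methyl is preferred because the ring building blocks 1, 15 and 18 already carry their methoxy groups and the pyrone route delivers the third oxygen of ring A as OMe. Methyl ethers also survive organolithium, methoxide, copper and hydrogenation conditions, which leaves benzyl free as the single temporary group. The forward step is one exhaustive Lewis-acid dealkylation that spares the diaryl ethers.

**22 to 21 and 19.** The D–O–E bond is cut at ring E C1. The oxygen stays with the doubly flanked phenol 21, and the electrophilic carbon in iodide 19 has only one ortho substituent. The opposite pairing would need a 2,6-dimethoxyaryl halide, the worst electrophile available. The forward reaction is a CuI-catalysed coupling of a hindered phenol with an ortho-substituted, electron-rich aryl iodide.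

**19 to 16 and 18.** The E–O–F bond is cut at ring F C1. The hindered oxygen belongs to iodophenol 16 and the aryl group comes from the unhindered boronic acid 18. In 16 the hydroxyl marks the carbon next to OMe and the iodine marks the carbon next to C–H, so the order of the two neighbours in ring E is fixed by functional-group identity. The coupling must leave the C–I bond alone, which an oxidative copper arylation at room temperature does.

**21 to 20, then to 14 and 17; 17 to 16 and 5.** The same logic is applied one ring pair earlier. Phenol 21 comes from benzyl ether 20. The B–O–C bond of 20 is cut into phenol 14 and iodide 17, and the C–O–D bond of 17 into 16 and boronic acid 5. Iodophenol 16 therefore serves for both ring C and ring E.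

**16 to 15.** The C–I bond is cut. Halogenation next to the free hydroxyl of 15 is the only regiochemical decision in the building of rings C and E.

**14 to 13 to 12.** Phenol 14 comes from benzyl ether 13, and 13 from the diol 12 by methylation of the two ring A hydroxyls. The benzyl group holds the one ring B oxygen that will later bind ring C.

**12 to 9 (key disconnection).** The ring A bond between the ether-bearing carbon and one neighbouring C–OH carbon is cut. This leads to the 6-aryloxymethyl-4-methoxy-2-pyrone 9. The neighbouring option, coupling a preformed ring A phenol to ring B, would buy the ring instead of making it and would need the most hindered aryl–oxygen coupling of the whole chain. The cut through ring A builds the ring from a triketide and places the ether oxygen before the ring exists. The forward reaction must open the lactone and steer the aryloxy-bearing carbon onto the ester carbonyl.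

**9 to 6 and 8; 8 to 7; 6 to 5 to 2 to 1.** The CH2–O bond of 9 is cut into phenol 6 and bromomethylpyrone 8, which comes from pyrone 7 by bromination of its methyl group. Phenol 6 comes from boronic acid 5 by oxidation, and 5 from the benzylated bromophenol 2, made from 1. Boronic acid 5 is therefore the common source of ring B (as phenol 6) and ring D (as the aryl donor for 17).

## Roads not taken

**Alternative 1:** Ring C would be cut between C6 and C1 and grown on the oxygen of 14 from dimethyl squarate A3. A β-metallated aryl vinyl ether of 14, the vinyllithium A4, would add to A3. After O-methylation this gives the 4-alkenylcyclobutenone A2. Heating A2 opens it to a dienylketene, which closes by 6π electrocyclization and tautomerizes to the A–B–C phenol A1. Arylation of A1 with 5 would give 20.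

- Merits: all five oxygens of ring C are placed by construction. The B–O–C ether is made as a vinyl ether, not by a hindered aryl coupling. The free hydroxyl appears exactly where ring D must be attached.
- Weak points: A4 has an aryloxide β to the carbanion and is prone to fragment. The sequence of vinyl ether formation, metallation, addition, methylation and thermolysis is linear. It must be run a second time for ring E on the tetramer 21. It does nothing for ring A.
- Comparison: in regiochemical certainty for rings C and E, and in avoiding the couplings of steps 12 and 14, this road is better. The pyrone plan offers convergence instead: iodophenol 16 is made once and used twice, and no organolithium chemistry is done on large intermediates. Its own ring-forming step (step 6) sits early, on small material.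

**Alternative 2:** Both ether bonds of ring E would be cut. The cationic complex A6, (η6-4,5-dichloro-1,2,3-trimethoxybenzene)(η5-cyclopentadienyl)ruthenium hexafluorophosphate, would undergo two SNAr reactions in one pot. The phenoxide of 21 attacks first at the chlorinated carbon next to C–H. The phenol A7 (3,4,5-trimethoxyphenol) then attacks at the chlorinated carbon next to OMe. The product is the ruthenium-bound hexamer A5, and decomplexation gives 22.

- Merits: the metal makes the arene electrophilic enough for hindered phenoxides under mild conditions. Two bonds form in one operation. The end game is highly convergent.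
- Weak points: the two C–Cl carbons differ only in their outer neighbour, and nothing but the order of addition and sterics tells them apart. Any leakage gives an isomeric hexamer that would be very hard to remove. The second substitution takes place on a ring already deactivated by the first aryloxy group. Ruthenium is stoichiometric and must be removed. Phenol 21 must still be made by other means.
- Comparison: this road is milder and at least as short for the last ring pair (one pot plus decomplexation against steps 11 and 14). The pyrone plan has the fixed assignment of the two neighbours through OH and I in 16, and copper in catalytic amount for the Ullmann couplings.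

**Alternative 3:** Ring B would be cut at one C–O(H) bond and at the A–O–B ether. Guaiacol A9 is ortho-oxygenated by O2 under [Cu(MeCN)4]PF6, a monovalent copper salt, with a bulky diamine to 3-methoxy-ortho-quinone A12. This is trapped at C5 by the oxygen of 2,4,6-trimethoxyphenol A10 to give quinone A8. Reduction would give catechol A11, and selective methylation of its outer hydroxyl would give 14.

- Merits: it is catalytic and uses O2. It builds the A–O–B ether from two cheap phenols without a hindered coupling. It reaches the stage of 14 in about three steps, against eight in the pyrone plan.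
- Weak points: the trapping phenol A10 is more easily oxidized than A9, so cross-coupling competes with self-coupling of A9 and with oxidation of A10. The two adjacent hydroxyls of A11 must be differentiated so that only the central one stays free, and nothing in the structure secures this.
- Comparison: this road is shorter to 14. The pyrone plan places the free hydroxyl unambiguously through the benzyl ether, reuses 5 for rings B and D, and has no oxidizable partner in its ring-forming step.

Key step: step 6

Remarks on the chemistry:
- Pyrone 7 is taken as purchased. It is also one O-methylation away from 4-hydroxy-6-methyl-2H-pyran-2-one.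
- The boron aryloxides present in step 15 before hydrolysis are an undefined mixture of open and cyclic bromoborates. They are treated as part of the work-up and not as a discrete intermediate.

## Route

Step 1
Reactants: 1 4-bromo-2,6-dimethoxyphenol
Product: 2 2-(benzyloxy)-5-bromo-1,3-dimethoxybenzene
Conditions: BnBr, K2CO3, DMF, rt
Reagents that add atoms: benzyl bromide, BrCc1ccccc1
Why: Williamson O-benzylation of a 2,6-dimethoxyphenoxide. The benzyl group marks the one oxygen of rings B and D that is freed later and is orthogonal to the methyl ethers.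

Step 2
Reactants: 2 2-(benzyloxy)-5-bromo-1,3-dimethoxybenzene
Product: 5 [4-(benzyloxy)-3,5-dimethoxyphenyl]boronic acid, via aryllithium 3 (not isolated), via lithium aryltriisopropoxyborate 4 (not isolated)
Conditions: n-BuLi, THF, −78 °C; B(OiPr)3, −78 °C to rt; aq. HCl
Reagents that add atoms: triisopropyl borate, CC(C)OB(OC(C)C)OC(C)C; water, O
Why: Bromine–lithium exchange at −78 °C is faster than any attack on the benzyl ether. The aryllithium is trapped by the borate and the ate complex is hydrolysed by acid, the standard borylation of an aryl bromide.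

Step 3
Reactants: 5 [4-(benzyloxy)-3,5-dimethoxyphenyl]boronic acid
Product: 6 4-(benzyloxy)-3,5-dimethoxyphenol
Conditions: 30% aq. H2O2, EtOH, rt
Reagents that add atoms: hydrogen peroxide, OO
Why: ipso-Hydroxylation of an arylboronic acid: peroxide adds to boron, the aryl group shifts to oxygen and the borate ester hydrolyses. Benzyl and methyl ethers are inert.

Step 4
Reactants: 7 4-methoxy-6-methyl-2H-pyran-2-one
Product: 8 6-(bromomethyl)-4-methoxy-2H-pyran-2-one
Conditions: NBS, AIBN (cat.), PhCF3, reflux
Reagents that add atoms: N-bromosuccinimide, O=C1CCC(=O)N1Br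
Why: Wohl–Ziegler radical bromination. The 6-methyl group is the only allylic-type C–H position, and radical conditions avoid ionic bromination at C3.

Step 5
Reactants: 6 4-(benzyloxy)-3,5-dimethoxyphenol; 8 6-(bromomethyl)-4-methoxy-2H-pyran-2-one
Product: 9 6-{[4-(benzyloxy)-3,5-dimethoxyphenoxy]methyl}-4-methoxy-2H-pyran-2-one
Conditions: K2CO3, acetone, reflux
Reagents that add atoms: none
Why: Williamson ether synthesis, SN2 of an unhindered phenoxide at a primary, vinylogously activated bromide. The future A–O–B ether oxygen is attached here without any aryl–oxygen coupling.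

Step 6
Reactants: 9 6-{[4-(benzyloxy)-3,5-dimethoxyphenoxy]methyl}-4-methoxy-2H-pyran-2-one
Product: 12 2-[4-(benzyloxy)-3,5-dimethoxyphenoxy]-5-methoxybenzene-1,3-diol, via open-chain keto ester 10 (not isolated), via cyclohexenedione 11 (not isolated)
Conditions: KOMe (4 equiv), MeOH, reflux, Ar; then aq. HCl, 0 °C
Reagents that add atoms: none
Why: Methoxide adds to the lactone carbonyl and the ring opens to the potassium dienolate of keto ester 10, in which the ester carbon C1 and C4 stay cis on the C2=C3 enol ether double bond (2E by the sequence rules). Proton transfer through methanol gives the minor C6 enolate, whose carbon is acidified by the ketone and the aryloxy group; it attacks the ester carbonyl and expels methoxide to give cyclohexenedione 11, which enolizes at once to the dianion of 12. The step joins two known reaction types, the base-induced opening of 4-methoxy-2-pyrones and the Claisen cyclization of 3,5-dioxoalkanoates to phloroglucinols (the laboratory counterpart of the polyketide cyclization), and applies them to a pyrone whose nucleophilic carbon carries an aryloxy group. Ring A closes through the C6–C1 bond, between the ether-bearing carbon and a neighbouring C–OH carbon, in a 6-(enolexo)-exo-trig closure. No stereocenter remains, since the one at the aryloxy carbon of 11 disappears on aromatization. The step needs C-acylation at C6 to win over O-acylation, which only returns 9, and over attack by C4, which would form a four-membered ring. Lactone formation is reversible under methoxide and aromatization is not, so the equilibrium drains into 12. Excess KOMe allows for the two phenoxides of 12, potassium avoids a chelated resting enolate of 10, and argon protects the electron-rich phenoxide.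

Step 7
Reactants: 12 2-[4-(benzyloxy)-3,5-dimethoxyphenoxy]-5-methoxybenzene-1,3-diol
Product: 13 2-[4-(benzyloxy)-3,5-dimethoxyphenoxy]-1,3,5-trimethoxybenzene
Conditions: Me2SO4, K2CO3, acetone, reflux
Reagents that add atoms: dimethyl sulfate, COS(=O)(=O)OC
Why: O-Methylation of phenols with dimethyl sulfate and carbonate in acetone, the standard conditions for phloroglucinol-type rings that keep C-alkylation down.

Step 8
Reactants: 13 2-[4-(benzyloxy)-3,5-dimethoxyphenoxy]-1,3,5-trimethoxybenzene
Product: 14 2,6-dimethoxy-4-(2,4,6-trimethoxyphenoxy)phenol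
Conditions: H2 (1 atm), 10% Pd/C, EtOAc/MeOH, rt
Reagents that add atoms: none
Why: Hydrogenolysis of the benzyl aryl ether. Methyl and diaryl ethers are untouched and no halogen is present.

Step 9
Reactants: 15 2,3,4-trimethoxyphenol
Product: 16 6-iodo-2,3,4-trimethoxyphenol
Conditions: I2, NaHCO3, THF/H2O, 0 °C to rt
Reagents that add atoms: iodine, II
Why: Electrophilic iodination through the phenoxide, which directs to its only free ortho position since para is blocked by OMe. The preference for the position next to OH over that next to OMe is the one seen in the halogenation of 4-methoxyphenols and of vanillin.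

Step 10
Reactants: 16 6-iodo-2,3,4-trimethoxyphenol; 5 [4-(benzyloxy)-3,5-dimethoxyphenyl]boronic acid
Product: 17 2-(benzyloxy)-5-(6-iodo-2,3,4-trimethoxyphenoxy)-1,3-dimethoxybenzene
Conditions: Cu(OAc)2 (1 equiv), pyridine, 4 Å molecular sieves, CH2Cl2, air, rt
Reagents that add atoms: none
Why: Chan–Lam–Evans O-arylation with divalent copper acetate. It is established at room temperature for doubly ortho-substituted iodophenols and leaves the C–I bond intact because no low-valent metal is present. The boronic acid has no ortho substituent.

Step 11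
Reactants: 16 6-iodo-2,3,4-trimethoxyphenol; 18 (3,4,5-trimethoxyphenyl)boronic acid
Product: 19 1-iodo-3,4,5-trimethoxy-2-(3,4,5-trimethoxyphenoxy)benzene
Conditions: Cu(OAc)2 (1 equiv), pyridine, 4 Å molecular sieves, CH2Cl2, air, rt
Reagents that add atoms: none
Why: The same Chan–Lam–Evans O-arylation as in step 10, with the commercial ring F boronic acid. The iodine survives for step 14.

Step 12
Reactants: 14 2,6-dimethoxy-4-(2,4,6-trimethoxyphenoxy)phenol; 17 2-(benzyloxy)-5-(6-iodo-2,3,4-trimethoxyphenoxy)-1,3-dimethoxybenzene
Product: 20 2-(benzyloxy)-5-{6-[2,6-dimethoxy-4-(2,4,6-trimethoxyphenoxy)phenoxy]-2,3,4-trimethoxyphenoxy}-1,3-dimethoxybenzene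
Conditions: CuI (20 mol%), picolinic acid (40 mol%), K3PO4, DMSO, 90 °C, Ar
Reagents that add atoms: none
Why: Ullmann-type diaryl ether coupling with copper monoiodide and picolinic acid, a system developed for ortho-substituted phenols and aryl halides. The oxygen comes from the doubly flanked phenol and the iodide has a single ortho substituent, the only workable polarity for this bond.

Step 13
Reactants: 20 2-(benzyloxy)-5-{6-[2,6-dimethoxy-4-(2,4,6-trimethoxyphenoxy)phenoxy]-2,3,4-trimethoxyphenoxy}-1,3-dimethoxybenzene
Product: 21 4-{6-[2,6-dimethoxy-4-(2,4,6-trimethoxyphenoxy)phenoxy]-2,3,4-trimethoxyphenoxy}-2,6-dimethoxyphenol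
Conditions: H2 (1 atm), 10% Pd/C, EtOAc/MeOH, rt
Reagents that add atoms: none
Why: Hydrogenolysis of the single benzyl ether, as in step 8. Compound 20 contains no halogen and its other ethers are stable.

Step 14
Reactants: 21 4-{6-[2,6-dimethoxy-4-(2,4,6-trimethoxyphenoxy)phenoxy]-2,3,4-trimethoxyphenoxy}-2,6-dimethoxyphenol; 19 1-iodo-3,4,5-trimethoxy-2-(3,4,5-trimethoxyphenoxy)benzene
Product: 22 5-[6-(4-{6-[2,6-dimethoxy-4-(2,4,6-trimethoxyphenoxy)phenoxy]-2,3,4-trimethoxyphenoxy}-2,6-dimethoxyphenoxy)-2,3,4-trimethoxyphenoxy]-1,2,3-trimethoxybenzene (the hexadeca-O-methyl ether of 23)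
Conditions: CuI (20 mol%), picolinic acid (40 mol%), K3PO4, DMSO, 90 °C, Ar
Reagents that add atoms: none
Why: The same Ullmann-type coupling as in step 12, joining the ring D oxygen to ring E C1. All other functions are ethers and inert.

Step 15
Reactants: 22 hexadeca-O-methyl ether of 23
Product: 23 5-[6-(4-{6-[2,6-dihydroxy-4-(2,4,6-trihydroxyphenoxy)phenoxy]-2,3,4-trihydroxyphenoxy}-2,6-dihydroxyphenoxy)-2,3,4-trihydroxyphenoxy]benzene-1,2,3-triol (CNP0114537.0)
Conditions: BBr3 (excess), CH2Cl2, −78 °C to rt, Ar; degassed MeOH/H2O, 0 °C
Reagents that add atoms: none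
Why: Lewis-acid cleavage of aryl methyl ethers: boron coordinates the methoxy oxygen and bromide attacks the methyl carbon. The diaryl ethers offer no sp3 carbon and stay intact. Work-up under argon with degassed solvents protects the free polyphenol.

## Compound list

1 | 4-bromo-2,6-dimethoxyphenol | COc1cc(Br)cc(OC)c1O | starting material
2 | 2-(benzyloxy)-5-bromo-1,3-dimethoxybenzene | COc1cc(Br)cc(OC)c1OCc1ccccc1 | intermediate
3 | [4-(benzyloxy)-3,5-dimethoxyphenyl]lithium | [Li]c1cc(OC)c(OCc2ccccc2)c(OC)c1 | intermediate (not isolated)
4 | lithium [4-(benzyloxy)-3,5-dimethoxyphenyl]tri(propan-2-yloxy)borate | [Li+].CC(C)O[B-](OC(C)C)(OC(C)C)c1cc(OC)c(OCc2ccccc2)c(OC)c1 | intermediate (not isolated)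
5 | [4-(benzyloxy)-3,5-dimethoxyphenyl]boronic acid | COc1cc(B(O)O)cc(OC)c1OCc1ccccc1 | intermediate
6 | 4-(benzyloxy)-3,5-dimethoxyphenol | COc1cc(O)cc(OC)c1OCc1ccccc1 | intermediate
7 | 4-methoxy-6-methyl-2H-pyran-2-one | COC1=CC(=O)OC(C)=C1 | starting material
8 | 6-(bromomethyl)-4-methoxy-2H-pyran-2-one | COC1=CC(=O)OC(CBr)=C1 | intermediate
9 | 6-{[4-(benzyloxy)-3,5-dimethoxyphenoxy]methyl}-4-methoxy-2H-pyran-2-one | COC1=CC(=O)OC(COc2cc(OC)c(OCc3ccccc3)c(OC)c2)=C1 | intermediate
10 | methyl (2E)-6-[4-(benzyloxy)-3,5-dimethoxyphenoxy]-3-methoxy-5-oxohex-2-enoate (present as its potassium enolate) | COC(=O)/C=C(/OC)CC(=O)COc1cc(OC)c(OCc2ccccc2)c(OC)c1 | intermediate (not isolated)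
11 | 2-[4-(benzyloxy)-3,5-dimethoxyphenoxy]-5-methoxycyclohex-4-ene-1,3-dione (racemic, transient) | COC1=CC(=O)C(Oc2cc(OC)c(OCc3ccccc3)c(OC)c2)C(=O)C1 | intermediate (not isolated)
12 | 2-[4-(benzyloxy)-3,5-dimethoxyphenoxy]-5-methoxybenzene-1,3-diol | COc1cc(O)c(Oc2cc(OC)c(OCc3ccccc3)c(OC)c2)c(O)c1 | intermediate
13 | 2-[4-(benzyloxy)-3,5-dimethoxyphenoxy]-1,3,5-trimethoxybenzene | COc1cc(OC)c(Oc2cc(OC)c(OCc3ccccc3)c(OC)c2)c(OC)c1 | intermediate
14 | 2,6-dimethoxy-4-(2,4,6-trimethoxyphenoxy)phenol | COc1cc(OC)c(Oc2cc(OC)c(O)c(OC)c2)c(OC)c1 | intermediate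
15 | 2,3,4-trimethoxyphenol | COc1ccc(O)c(OC)c1OC | starting material
16 | 6-iodo-2,3,4-trimethoxyphenol | Oc1c(I)cc(OC)c(OC)c1OC | intermediate
17 | 2-(benzyloxy)-5-(6-iodo-2,3,4-trimethoxyphenoxy)-1,3-dimethoxybenzene | COc1cc(Oc2c(I)cc(OC)c(OC)c2OC)cc(OC)c1OCc1ccccc1 | intermediate
18 | (3,4,5-trimethoxyphenyl)boronic acid | COc1cc(B(O)O)cc(OC)c1OC | starting material
19 | 1-iodo-3,4,5-trimethoxy-2-(3,4,5-trimethoxyphenoxy)benzene | COc1cc(Oc2c(I)cc(OC)c(OC)c2OC)cc(OC)c1OC | intermediate
20 | 2-(benzyloxy)-5-{6-[2,6-dimethoxy-4-(2,4,6-trimethoxyphenoxy)phenoxy]-2,3,4-trimethoxyphenoxy}-1,3-dimethoxybenzene | COc1cc(OC)c(Oc2cc(OC)c(Oc3cc(OC)c(OC)c(OC)c3Oc3cc(OC)c(OCc4ccccc4)c(OC)c3)c(OC)c2)c(OC)c1 | intermediate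
21 | 4-{6-[2,6-dimethoxy-4-(2,4,6-trimethoxyphenoxy)phenoxy]-2,3,4-trimethoxyphenoxy}-2,6-dimethoxyphenol | COc1cc(OC)c(Oc2cc(OC)c(Oc3cc(OC)c(OC)c(OC)c3Oc3cc(OC)c(O)c(OC)c3)c(OC)c2)c(OC)c1 | intermediate
22 | 5-[6-(4-{6-[2,6-dimethoxy-4-(2,4,6-trimethoxyphenoxy)phenoxy]-2,3,4-trimethoxyphenoxy}-2,6-dimethoxyphenoxy)-2,3,4-trimethoxyphenoxy]-1,2,3-trimethoxybenzene | COc1cc(OC)c(Oc2cc(OC)c(Oc3cc(OC)c(OC)c(OC)c3Oc3cc(OC)c(Oc4cc(OC)c(OC)c(OC)c4Oc4cc(OC)c(OC)c(OC)c4)c(OC)c3)c(OC)c2)c(OC)c1 | intermediate
23 | 5-[6-(4-{6-[2,6-dihydroxy-4-(2,4,6-trihydroxyphenoxy)phenoxy]-2,3,4-trihydroxyphenoxy}-2,6-dihydroxyphenoxy)-2,3,4-trihydroxyphenoxy]benzene-1,2,3-triol | Oc1cc(O)c(Oc2cc(O)c(Oc3cc(O)c(O)c(O)c3Oc3cc(O)c(Oc4cc(O)c(O)c(O)c4Oc4cc(O)c(O)c(O)c4)c(O)c3)c(O)c2)c(O)c1 | target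

## Step count and risks

Total step count: 15. Longest linear sequence: 11 steps (steps 1, 2, 3, 5, 6, 7, 8, 12, 13, 14, 15, from 1 to 23).

**Step 6 (key step).** The opened anion may rest as the delocalized dienolate and simply return to the pyrone, because the C6 enolate is a minor tautomer. The aryloxy-bearing carbon is more hindered and the β-methoxyacrylate ester less electrophilic than in the unsubstituted case. Prolonged heating could then favour retro-Claisen cleavage at the C5 ketone over ring closure.
Fallback, setting out from bromide 2: the ether is made conventionally. Ullmann coupling of 2 with purchased 2,4,6-trimethoxyphenol A10 under CuI, picolinic acid and K3PO4 in DMSO should give 13 directly, and the route is rejoined at 13. Ring A is then bought, not built, and the pyrone ring transformation is abandoned for this ring only.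

**Step 12.** C–O bond formation between a doubly flanked phenoxide and an ortho-substituted, electron-rich aryl iodide may be slow. Protodeiodination of 17 and oxidative degradation of the phenoxide of 14 could then take over.
Fallback, setting out from 14: SNAr with 6-fluoro-2,3,4-trimethoxybenzaldehyde F1 (K2CO3, DMF, 120 °C) should give the diaryl ether aldehyde F2. F1 is made from 5-fluoro-1,2,3-trimethoxybenzene by lithiation between F and OMe and a DMF quench. Baeyer–Villiger oxidation of F2 with mCPBA gives the aryl formate F3, and methanolysis (K2CO3, MeOH) gives the A–B–C phenol F4, identical with A1. Chan–Lam coupling of F4 with boronic acid 5 under the conditions of step 10 returns to the route at 20.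

**Step 14.** The same slow coupling as in step 12, now with the larger phenol 21, where the same side reactions consume more valuable material.
Fallback, setting out from 21: SNAr with aldehyde F1 should give the pentamer aldehyde F5. Baeyer–Villiger oxidation gives the formate F6 and methanolysis the pentamer phenol F7. Chan–Lam coupling of F7 with boronic acid 18 rejoins the route at 22.

**Step 15.** Partly demethylated boron aryloxides may precipitate and stop the sixteen-fold cleavage short. The free polyphenol may also oxidize during isolation and purification.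
Fallback, setting out from 22: the crude product of the BBr3 treatment is not purified but peracetylated (Ac2O, pyridine, DMAP) to the hexadecaacetate F8. F8 is stable and can be chromatographed on silica, where under-demethylated material separates and can be resubmitted. Acid-catalysed methanolysis of F8 (HCl from AcCl in degassed MeOH, Ar) then releases 23.

**Step 10 (and step 11, same type).** O-Arylation of the doubly ortho-substituted phenol 16 may be slow. The boronic acid is then lost through protodeboronation and homocoupling, and the electron-rich phenol is oxidized by divalent copper and air.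
Fallback, setting out from bromide 2: bromine–lithium exchange (via 3) and an iodine quench give 2-(benzyloxy)-5-iodo-1,3-dimethoxybenzene F9. One-pot oxidation with mCPBA and TsOH in MeCN, then trapping with 1,3,5-trimethoxybenzene, gives the aryl(2,4,6-trimethoxyphenyl)iodonium tosylate F10. Metal-free arylation of 16 with F10 (K2CO3, MeCN, 50 °C) transfers the less electron-rich aryl group by ligand coupling at iodine and returns to the route at 17.

**Step 9.** Iodination may occur in part at C5, next to OMe, or twice. Iodine may also oxidize the electron-rich phenol towards a quinone.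
Fallback, setting out from 15: protection as the methoxymethyl ether F11 (MOMCl, i-Pr2NEt) is followed by directed ortho-lithiation next to the OMOM group (n-BuLi, THF, 0 °C) and an iodine quench to the iodide F12. Acidic methanolysis (HCl, MeOH) returns to the route at 16.

## Further compounds

F0 | step 6 | none | none
F1 | step 12 | 6-fluoro-2,3,4-trimethoxybenzaldehyde | COc1cc(F)c(C=O)c(OC)c1OC
F2 | step 12 | 6-[2,6-dimethoxy-4-(2,4,6-trimethoxyphenoxy)phenoxy]-2,3,4-trimethoxybenzaldehyde | COc1cc(Oc2c(OC)cc(Oc3c(OC)cc(OC)cc3OC)cc2OC)c(C=O)c(OC)c1OC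
F3 | step 12 | 6-[2,6-dimethoxy-4-(2,4,6-trimethoxyphenoxy)phenoxy]-2,3,4-trimethoxyphenyl formate | COc1cc(Oc2c(OC)cc(Oc3c(OC)cc(OC)cc3OC)cc2OC)c(OC=O)c(OC)c1OC
F4 | step 12 | 6-[2,6-dimethoxy-4-(2,4,6-trimethoxyphenoxy)phenoxy]-2,3,4-trimethoxyphenol (same compound as A1) | COc1cc(Oc2c(OC)cc(Oc3c(OC)cc(OC)cc3OC)cc2OC)c(O)c(OC)c1OC
F5 | step 14 | 6-(4-{6-[2,6-dimethoxy-4-(2,4,6-trimethoxyphenoxy)phenoxy]-2,3,4-trimethoxyphenoxy}-2,6-dimethoxyphenoxy)-2,3,4-trimethoxybenzaldehyde | COc1cc(OC)c(Oc2cc(OC)c(Oc3cc(OC)c(OC)c(OC)c3Oc3cc(OC)c(Oc4cc(OC)c(OC)c(OC)c4C=O)c(OC)c3)c(OC)c2)c(OC)c1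
F6 | step 14 | 6-(4-{6-[2,6-dimethoxy-4-(2,4,6-trimethoxyphenoxy)phenoxy]-2,3,4-trimethoxyphenoxy}-2,6-dimethoxyphenoxy)-2,3,4-trimethoxyphenyl formate | COc1cc(OC)c(Oc2cc(OC)c(Oc3cc(OC)c(OC)c(OC)c3Oc3cc(OC)c(Oc4cc(OC)c(OC)c(OC)c4OC=O)c(OC)c3)c(OC)c2)c(OC)c1
F7 | step 14 | 6-(4-{6-[2,6-dimethoxy-4-(2,4,6-trimethoxyphenoxy)phenoxy]-2,3,4-trimethoxyphenoxy}-2,6-dimethoxyphenoxy)-2,3,4-trimethoxyphenol | COc1cc(OC)c(Oc2cc(OC)c(Oc3cc(OC)c(OC)c(OC)c3Oc3cc(OC)c(Oc4cc(OC)c(OC)c(OC)c4O)c(OC)c3)c(OC)c2)c(OC)c1
F8 | step 15 | hexadecaacetate of 23 (all sixteen hydroxyls as acetates) | CC(=O)Oc1cc(OC(C)=O)c(Oc2cc(OC(C)=O)c(Oc3cc(OC(C)=O)c(OC(C)=O)c(OC(C)=O)c3Oc3cc(OC(C)=O)c(Oc4cc(OC(C)=O)c(OC(C)=O)c(OC(C)=O)c4Oc4cc(OC(C)=O)c(OC(C)=O)c(OC(C)=O)c4)c(OC(C)=O)c3)c(OC(C)=O)c2)c(OC(C)=O)c1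
F9 | step 10 | 2-(benzyloxy)-5-iodo-1,3-dimethoxybenzene | COc1cc(I)cc(OC)c1OCc1ccccc1
F10 | step 10 | [4-(benzyloxy)-3,5-dimethoxyphenyl](2,4,6-trimethoxyphenyl)iodonium 4-methylbenzenesulfonate | COc1cc(OC)c([I+]c2cc(OC)c(OCc3ccccc3)c(OC)c2)c(OC)c1.Cc1ccc(S(=O)(=O)[O-])cc1
F11 | step 9 | 1,2,3-trimethoxy-4-(methoxymethoxy)benzene | COCOc1ccc(OC)c(OC)c1OC
F12 | step 9 | 1-iodo-3,4,5-trimethoxy-2-(methoxymethoxy)benzene | COCOc1c(I)cc(OC)c(OC)c1OC
A1 | alternative 1 | 6-[2,6-dimethoxy-4-(2,4,6-trimethoxyphenoxy)phenoxy]-2,3,4-trimethoxyphenol | COc1cc(Oc2c(OC)cc(Oc3c(OC)cc(OC)cc3OC)cc2OC)c(O)c(OC)c1OC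
A2 | alternative 1 | 4-{(E)-2-[2,6-dimethoxy-4-(2,4,6-trimethoxyphenoxy)phenoxy]ethenyl}-2,3,4-trimethoxycyclobut-2-en-1-one (racemic) | COC1=C(OC)C(OC)(/C=C/Oc2c(OC)cc(Oc3c(OC)cc(OC)cc3OC)cc2OC)C1=O
A3 | alternative 1 | dimethyl squarate (3,4-dimethoxycyclobut-3-ene-1,2-dione) | COC1=C(OC)C(=O)C1=O
A4 | alternative 1 | {(E)-2-[2,6-dimethoxy-4-(2,4,6-trimethoxyphenoxy)phenoxy]ethenyl}lithium | [Li]/C=C/Oc1c(OC)cc(Oc2c(OC)cc(OC)cc2OC)cc1OC
A5 | alternative 2 | hexadeca-O-methyl ether of the target, bound η6 through ring E to cyclopentadienylruthenium hexafluorophosphate | COc1cc(OC)c(Oc2cc(OC)c(Oc3cc(OC)c(OC)c(OC)c3Oc3cc(OC)c(Oc4cc(OC)c(OC)c(OC)c4Oc4cc(OC)c(OC)c(OC)c4)c(OC)c3)c(OC)c2)c(OC)c1.[Ru+2].c1cc[cH-]c1.F[P-](F)(F)(F)(F)F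
A6 | alternative 2 | (η6-4,5-dichloro-1,2,3-trimethoxybenzene)(η5-cyclopentadienyl)ruthenium hexafluorophosphate | COc1cc(Cl)c(Cl)c(OC)c1OC.[Ru+2].c1cc[cH-]c1.F[P-](F)(F)(F)(F)F
A7 | alternative 2 | 3,4,5-trimethoxyphenol | COc1cc(O)cc(OC)c1OC
A8 | alternative 3 | 3-methoxy-5-(2,4,6-trimethoxyphenoxy)cyclohexa-3,5-diene-1,2-dione | COC1=CC(Oc2c(OC)cc(OC)cc2OC)=CC(=O)C1=O
A9 | alternative 3 | guaiacol (2-methoxyphenol) | COc1ccccc1O
A10 | alternative 3 | 2,4,6-trimethoxyphenol | COc1cc(OC)c(O)c(OC)c1
A11 | alternative 3 | 3-methoxy-5-(2,4,6-trimethoxyphenoxy)benzene-1,2-diol | COc1cc(Oc2c(OC)cc(OC)cc2OC)cc(O)c1O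
A12 | alternative 3 | 3-methoxy-ortho-quinone (3-methoxycyclohexa-3,5-diene-1,2-dione) | COC1=CC=CC(=O)C1=O
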